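## Retr­osynthetic overview

1. Target 29 ⇐ bis-silyl ether 28. The pyran ring is closed last, by invertive intramolecular Mitsunobu etherification (O1–C2) of the (R)-carbinol 27, whose stereocentre comes from CBS reduction of ketone 25.
2. 25 ⇐ enone 24 ⇐ intermolecular aldol union of acetophenone (21) with the fully assembled biaryl aldehyde 20. This is the key C–C bond (flavan C3–C4).
3. 20 ⇐ 15 by MOM-directed ortho-lithiation/formylation of the symmetric A ring (only one kind of C–H), then protecting-group adjustment.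
4. 15 ⇐ arylacetylene 13 + o-iodophenol 8 by Sonogashira coupling/5-endo cyclisation. The benzofuran is the first heterocycle formed, the chroman the second.
5. 13 ⇐ symmetric 2',6'-dihydroxy-4'-methoxyacetophenone (9); 8 ⇐ 3-methoxy-2-methylphenol (1) by Ir C–H borylation/oxidation and directed ortho-iodination.

Assumption: 1 and 9 are bought as catalogue chemicals.

Abbreviations: TIPS = triisopropylsilyl, MOM = methoxymethyl, Bn = benzyl, BfT = 4-methoxy-5-methyl-6-(triisopropylsilyloxy)-1-benzofuran-2-yl.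

## Route

Step 1
Reactants: 1 3-methoxy-2-methylphenol
Product: 2 triisopropyl(3-methoxy-2-methylphenoxy)silane
Conditions: TIPSCl, imidazole, DMF, rt
Reagents that add atoms: chlorotriisopropylsilane CC(C)[Si](Cl)(C(C)C)C(C)C
Why: Imidazole-promoted silyl etherification of the phenol gives a bulky, non-coordinating ether that later blocks lithiation at its ortho position.

Step 2
Reactants: 2 triisopropyl(3-methoxy-2-methylphenoxy)silane
Product: 4 3-methoxy-4-methyl-5-(triisopropylsilyloxy)phenol, via aryl pinacolboronate 3 (not isolated)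
Conditions: [Ir(OMe)(cod)]2 (1.5 mol %), dtbpy (3 mol %), B2pin2 (1.0 equiv), THF, 80 °C; then Oxone, acetone–H2O, rt
Reagents that add atoms: potassium peroxymonosulfate (Oxone) OOS(=O)(=O)[O-].[K+] (the phenol oxygen); bis(pinacolato)diboron CC1(C)OB(OC1(C)C)B1OC(C)(C)C(C)(C)O1 (Bpin of 3 only)
Why: Sterically controlled Ir-catalysed C–H borylation (Hartwig–Miyaura type) reaches only C5, the one C–H with no ortho substituent, and the boronate is oxidised in the same pot to the phenol at that site.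

Step 3
Reactants: 4 3-methoxy-4-methyl-5-(triisopropylsilyloxy)phenol
Product: 5 triisopropyl[3-methoxy-5-(methoxymethoxy)-2-methylphenoxy]silane
Conditions: MOMCl, i-Pr2NEt, CH2Cl2, 0 °C → rt
Reagents that add atoms: chloromethyl methyl ether COCCl
Why: O-alkylation of the phenol (Williamson type) installs a strong ortho-directing group on the new oxygen.

Step 4
Reactants: 5 triisopropyl[3-methoxy-5-(methoxymethoxy)-2-methylphenoxy]silane
Product: 7 [4-iodo-3-methoxy-5-(methoxymethoxy)-2-methylphenoxy]triisopropylsilane, via aryllithium 6 (not isolated)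
Conditions: n-BuLi, TMEDA, THF, 0 °C; then I2, −78 °C → rt
Reagents that add atoms: iodine II; n-butyllithium [Li]CCCC (Li of 6 only)
Why: Directed ortho-metalation occurs at the C–H flanked by the cooperating OMOM and OMe groups (the OTIPS-flanked C–H is shielded and unactivated), and the aryllithium is trapped by iodine.

Step 5
Reactants: 7 [4-iodo-3-methoxy-5-(methoxymethoxy)-2-methylphenoxy]triisopropylsilane
Product: 8 2-iodo-3-methoxy-4-methyl-5-(triisopropylsilyloxy)phenol
Conditions: conc. HCl (cat.), MeOH–THF, 40 °C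
Reagents that add atoms: none
Why: Acid-catalysed acetal exchange with methanol removes MOM, while the hindered aryl TIPS ether and the aryl iodide are stable to dilute acid.

Step 6
Reactants: 9 1-(2,6-dihydroxy-4-methoxyphenyl)ethan-1-one
Product: 10 1-[4-methoxy-2,6-bis(methoxymethoxy)phenyl]ethan-1-one
Conditions: NaH, MOMCl, DMF, 0 °C → rt
Reagents that add atoms: chloromethyl methyl ether COCCl
Why: Double Williamson etherification of the two chelated phenols through their sodium phenoxides; the symmetry of 9 makes the product unambiguous.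

Step 7
Reactants: 10 1-[4-methoxy-2,6-bis(methoxymethoxy)phenyl]ethan-1-one
Product: 13 2-ethynyl-5-methoxy-1,3-bis(methoxymethoxy)benzene, via enol diethyl phosphate 11 (not isolated), via lithium acetylide 12 (not isolated)
Conditions: LDA (1.1 equiv), THF, −78 °C; ClP(O)(OEt)2, −78 °C → rt; LDA (2.3 equiv), −78 °C → rt; H2O
Reagents that add atoms: diethyl chlorophosphate CCOP(=O)(Cl)OCC (phosphate of 11 only); lithium diisopropylamide [Li]N(C(C)C)C(C)C (Li of 12 only); nothing from either remains in 13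
Why: Negishi's methyl ketone to alkyne procedure: O-phosphorylation of the enolate, then base-induced elimination of diethyl phosphate, with the acetylide protonated on work-up.

Step 8
Reactants: 8 2-iodo-3-methoxy-4-methyl-5-(triisopropylsilyloxy)phenol; 13 2-ethynyl-5-methoxy-1,3-bis(methoxymethoxy)benzene
Product: 15 4-methoxy-2-[4-methoxy-2,6-bis(methoxymethoxy)phenyl]-5-methyl-6-(triisopropylsilyloxy)-1-benzofuran, via 2-alkynylphenol 14 (not isolated)
Conditions: PdCl2(PPh3)2 (5 mol %), CuI (10 mol %), Et3N–DMF, 70 °C, Ar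
Reagents that add atoms: none
Why: Sonogashira coupling followed in the same pot by metal-promoted 5-endo-dig hydroalkoxylation by the only free phenol (the A-ring oxygens are MOM-capped) gives the 2-arylbenzofuran.

Step 9
Reactants: 15 4-methoxy-2-[4-methoxy-2,6-bis(methoxymethoxy)phenyl]-5-methyl-6-(triisopropylsilyloxy)-1-benzofuran
Product: 17 6-methoxy-2,4-bis(methoxymethoxy)-3-(BfT)benzaldehyde, via aryllithium 16 (not isolated)
Conditions: n-BuLi, TMEDA, THF, −20 → 0 °C; DMF, 0 °C → rt; H2O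
Reagents that add atoms: N,N-dimethylformamide CN(C)C=O (formyl C and O); n-butyllithium [Li]CCCC (Li of 16 only)
Why: Directed ortho-metalation/formylation: the two A-ring C–H bonds flanked by OMOM and OMe are equivalent by symmetry, so only one aldehyde can form.

Step 10
Reactants: 17 6-methoxy-2,4-bis(methoxymethoxy)-3-(BfT)benzaldehyde
Product: 18 2,4-dihydroxy-6-methoxy-3-(BfT)benzaldehyde
Conditions: 3 M aq. HCl–MeOH–THF, 45 °C
Reagents that add atoms: none
Why: Acidic methanolysis cleaves both MOM acetals (the one ortho to the formyl group fastest), and the methyl-flanked aryl TIPS ether survives.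

Step 11
Reactants: 18 2,4-dihydroxy-6-methoxy-3-(BfT)benzaldehyde
Product: 19 2-hydroxy-6-methoxy-3-(BfT)-4-(triisopropylsilyloxy)benzaldehyde
Conditions: TIPSCl (1.2 equiv), imidazole, DMF, 0 °C → rt
Reagents that add atoms: chlorotriisopropylsilane CC(C)[Si](Cl)(C(C)C)C(C)C
Why: Chemoselective silylation: the 4-OH para to the formyl group is free and acidic, whereas the 2-OH is hydrogen-bonded to C=O and flanked on both sides.

Step 12
Reactants: 19 2-hydroxy-6-methoxy-3-(BfT)-4-(triisopropylsilyloxy)benzaldehyde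
Product: 20 2-(benzyloxy)-6-methoxy-3-(BfT)-4-(triisopropylsilyloxy)benzaldehyde
Conditions: BnOH, PPh3, DIAD, THF, 0 °C → rt
Reagents that add atoms: benzyl alcohol OCc1ccccc1
Why: Mitsunobu O-alkylation benzylates the acidic chelated phenol under neutral conditions that do not endanger the aryl silyl ethers.

Step 13
Reactants: 20 2-(benzyloxy)-6-methoxy-3-(BfT)-4-(triisopropylsilyloxy)benzaldehyde; 21 acetophenone
Product: 23 3-[2-(benzyloxy)-6-methoxy-3-(BfT)-4-(triisopropylsilyloxy)phenyl]-3-hydroxy-1-phenylpropan-1-one (racemic), via acetophenone lithium enolate 22 (not isolated)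
Conditions: 21, LDA, THF, −78 °C; then 20, −78 °C, 1 h; AcOH, −78 °C
Reagents that add atoms: lithium diisopropylamide [Li]N(C(C)C)C(C)C (Li of 22 only)
Why: Intermolecular aldol addition of a preformed lithium enolate to a non-enolisable aldehyde makes the flavan C3–C4 bond; the new carbinol centre is racemic and is removed in the next step.

Step 14
Reactants: 23 3-[2-(benzyloxy)-6-methoxy-3-(BfT)-4-(triisopropylsilyloxy)phenyl]-3-hydroxy-1-phenylpropan-1-one
Product: 24 (E)-3-[2-(benzyloxy)-6-methoxy-3-(BfT)-4-(triisopropylsilyloxy)phenyl]-1-phenylprop-2-en-1-one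
Conditions: MsCl, Et3N, CH2Cl2, 0 °C → rt
Reagents that add atoms: none
Why: Mesylation and E1cB elimination (aldol dehydration) give the conjugated enone in the thermodynamically favoured E geometry.

Step 15
Reactants: 24 (E)-3-[2-(benzyloxy)-6-methoxy-3-(BfT)-4-(triisopropylsilyloxy)phenyl]-1-phenylprop-2-en-1-one
Product: 25 3-[2-(benzyloxy)-6-methoxy-3-(BfT)-4-(triisopropylsilyloxy)phenyl]-1-phenylpropan-1-one
Conditions: H2 (1 atm), 10 % Pd/C, Ph2S (cat.), EtOAc, rt
Reagents that add atoms: none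
Why: Sulfide-poisoned heterogeneous hydrogenation saturates the enone C=C while the aryl ketone, the aryl benzyl ether and the benzofuran are left intact.

Step 16
Reactants: 25 3-[2-(benzyloxy)-6-methoxy-3-(BfT)-4-(triisopropylsilyloxy)phenyl]-1-phenylpropan-1-one
Product: 26 (1R)-3-[2-(benzyloxy)-6-methoxy-3-(BfT)-4-(triisopropylsilyloxy)phenyl]-1-phenylpropan-1-ol
Conditions: (S)-Me-CBS (20 mol %), BH3·SMe2, THF, −20 °C; MeOH
Reagents that add atoms: none
Why: Corey–Bakshi–Shibata reduction: with phenyl as the large and the CH2 chain as the small substituent, the (S)-oxazaborolidine directs hydride to the Si face and sets the (R)-carbinol.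

Step 17
Reactants: 26 (1R)-3-[2-(benzyloxy)-6-methoxy-3-(BfT)-4-(triisopropylsilyloxy)phenyl]-1-phenylpropan-1-ol
Product: 27 2-[(3R)-3-hydroxy-3-phenylpropyl]-3-methoxy-6-(BfT)-5-(triisopropylsilyloxy)phenol
Conditions: H2 (1 atm), 10 % Pd/C, EtOAc, rt
Reagents that add atoms: none
Why: Hydrogenolysis of the aryl benzyl ether frees the phenol; the unactivated secondary benzylic alcohol and the benzofuran are not reduced under neutral conditions at 1 atm, so the stereocentre is untouched.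

Step 18
Reactants: 27 2-[(3R)-3-hydroxy-3-phenylpropyl]-3-methoxy-6-(BfT)-5-(triisopropylsilyloxy)phenol
Product: 28 (2S)-5-methoxy-8-(BfT)-2-phenyl-7-(triisopropylsilyloxy)chromane
Conditions: PPh3, DIAD, THF (0.02 M), 0 °C → rt
Reagents that add atoms: none
Why: Intramolecular Mitsunobu etherification: the phenol displaces the activated benzylic oxyphosphonium in an SN2 six-membered ring closure with inversion, converting the (R)-carbinol into the (2S)-flavan.

Step 19
Reactants: 28 (2S)-5-methoxy-8-(BfT)-2-phenyl-7-(triisopropylsilyloxy)chromane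
Product: 29 (2S)-8-(6-hydroxy-4-methoxy-5-methyl-1-benzofuran-2-yl)-5-methoxy-2-phenyl-3,4-dihydro-2H-chromen-7-ol
Conditions: TBAF, AcOH, THF, 0 °C → rt
Reagents that add atoms: none
Why: Fluoride-induced cleavage of both aryl silyl ethers under buffered conditions that cannot affect the C2 stereocentre gives the target.

## Compound list

1 | 3-methoxy-2-methylphenol | COc1cccc(O)c1C | starting material
2 | triisopropyl(3-methoxy-2-methylphenoxy)silane | COc1cccc(O[Si](C(C)C)(C(C)C)C(C)C)c1C | intermediate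
3 | 2-[3-methoxy-4-methyl-5-(triisopropylsilyloxy)phenyl]-4,4,5,5-tetramethyl-1,3,2-dioxaborolane | COc1cc(B2OC(C)(C)C(C)(C)O2)cc(O[Si](C(C)C)(C(C)C)C(C)C)c1C | intermediate
4 | 3-methoxy-4-methyl-5-(triisopropylsilyloxy)phenol | COc1cc(O)cc(O[Si](C(C)C)(C(C)C)C(C)C)c1C | intermediate
5 | triisopropyl[3-methoxy-5-(methoxymethoxy)-2-methylphenoxy]silane | COCOc1cc(OC)c(C)c(O[Si](C(C)C)(C(C)C)C(C)C)c1 | intermediate
6 | [2-methoxy-6-(methoxymethoxy)-3-methyl-4-(triisopropylsilyloxy)phenyl]lithium | COCOc1cc(O[Si](C(C)C)(C(C)C)C(C)C)c(C)c(OC)c1[Li] | intermediate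
7 | [4-iodo-3-methoxy-5-(methoxymethoxy)-2-methylphenoxy]triisopropylsilane | COCOc1cc(O[Si](C(C)C)(C(C)C)C(C)C)c(C)c(OC)c1I | intermediate
8 | 2-iodo-3-methoxy-4-methyl-5-(triisopropylsilyloxy)phenol | Oc1cc(O[Si](C(C)C)(C(C)C)C(C)C)c(C)c(OC)c1I | intermediate
9 | 1-(2,6-dihydroxy-4-methoxyphenyl)ethan-1-one | CC(=O)c1c(O)cc(OC)cc1O | starting material
10 | 1-[4-methoxy-2,6-bis(methoxymethoxy)phenyl]ethan-1-one | CC(=O)c1c(OCOC)cc(OC)cc1OCOC | intermediate
11 | diethyl 1-[4-methoxy-2,6-bis(methoxymethoxy)phenyl]ethenyl phosphate | C=C(OP(=O)(OCC)OCC)c1c(OCOC)cc(OC)cc1OCOC | intermediate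
12 | {[4-methoxy-2,6-bis(methoxymethoxy)phenyl]ethynyl}lithium | [Li]C#Cc1c(OCOC)cc(OC)cc1OCOC | intermediate
13 | 2-ethynyl-5-methoxy-1,3-bis(methoxymethoxy)benzene | C#Cc1c(OCOC)cc(OC)cc1OCOC | intermediate
14 | 2-{[4-methoxy-2,6-bis(methoxymethoxy)phenyl]ethynyl}-3-methoxy-4-methyl-5-(triisopropylsilyloxy)phenol | COCOc1cc(OC)cc(OCOC)c1C#Cc1c(O)cc(O[Si](C(C)C)(C(C)C)C(C)C)c(C)c1OC | intermediate
15 | 4-methoxy-2-[4-methoxy-2,6-bis(methoxymethoxy)phenyl]-5-methyl-6-(triisopropylsilyloxy)-1-benzofuran | COCOc1cc(OC)cc(OCOC)c1-c1cc2c(OC)c(C)c(O[Si](C(C)C)(C(C)C)C(C)C)cc2o1 | intermediate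
16 | {2-methoxy-4,6-bis(methoxymethoxy)-5-[4-methoxy-5-methyl-6-(triisopropylsilyloxy)-1-benzofuran-2-yl]phenyl}lithium | COCOc1c([Li])c(OC)cc(OCOC)c1-c1cc2c(OC)c(C)c(O[Si](C(C)C)(C(C)C)C(C)C)cc2o1 | intermediate
17 | 6-methoxy-2,4-bis(methoxymethoxy)-3-[4-methoxy-5-methyl-6-(triisopropylsilyloxy)-1-benzofuran-2-yl]benzaldehyde | COCOc1c(C=O)c(OC)cc(OCOC)c1-c1cc2c(OC)c(C)c(O[Si](C(C)C)(C(C)C)C(C)C)cc2o1 | intermediate
18 | 2,4-dihydroxy-6-methoxy-3-[4-methoxy-5-methyl-6-(triisopropylsilyloxy)-1-benzofuran-2-yl]benzaldehyde | O=Cc1c(OC)cc(O)c(-c2cc3c(OC)c(C)c(O[Si](C(C)C)(C(C)C)C(C)C)cc3o2)c1O | intermediate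
19 | 2-hydroxy-6-methoxy-3-[4-methoxy-5-methyl-6-(triisopropylsilyloxy)-1-benzofuran-2-yl]-4-(triisopropylsilyloxy)benzaldehyde | O=Cc1c(OC)cc(O[Si](C(C)C)(C(C)C)C(C)C)c(-c2cc3c(OC)c(C)c(O[Si](C(C)C)(C(C)C)C(C)C)cc3o2)c1O | intermediate
20 | 2-(benzyloxy)-6-methoxy-3-[4-methoxy-5-methyl-6-(triisopropylsilyloxy)-1-benzofuran-2-yl]-4-(triisopropylsilyloxy)benzaldehyde | O=Cc1c(OC)cc(O[Si](C(C)C)(C(C)C)C(C)C)c(-c2cc3c(OC)c(C)c(O[Si](C(C)C)(C(C)C)C(C)C)cc3o2)c1OCc1ccccc1 | intermediate
21 | acetophenone | CC(=O)c1ccccc1 | starting material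
22 | lithium 1-phenylethen-1-olate | [Li]OC(=C)c1ccccc1 | intermediate
23 | 3-{2-(benzyloxy)-6-methoxy-3-[4-methoxy-5-methyl-6-(triisopropylsilyloxy)-1-benzofuran-2-yl]-4-(triisopropylsilyloxy)phenyl}-3-hydroxy-1-phenylpropan-1-one (racemic) | O=C(CC(O)c1c(OC)cc(O[Si](C(C)C)(C(C)C)C(C)C)c(-c2cc3c(OC)c(C)c(O[Si](C(C)C)(C(C)C)C(C)C)cc3o2)c1OCc1ccccc1)c1ccccc1 | intermediate
24 | (E)-3-{2-(benzyloxy)-6-methoxy-3-[4-methoxy-5-methyl-6-(triisopropylsilyloxy)-1-benzofuran-2-yl]-4-(triisopropylsilyloxy)phenyl}-1-phenylprop-2-en-1-one | O=C(/C=C/c1c(OC)cc(O[Si](C(C)C)(C(C)C)C(C)C)c(-c2cc3c(OC)c(C)c(O[Si](C(C)C)(C(C)C)C(C)C)cc3o2)c1OCc1ccccc1)c1ccccc1 | intermediate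
25 | 3-{2-(benzyloxy)-6-methoxy-3-[4-methoxy-5-methyl-6-(triisopropylsilyloxy)-1-benzofuran-2-yl]-4-(triisopropylsilyloxy)phenyl}-1-phenylpropan-1-one | O=C(CCc1c(OC)cc(O[Si](C(C)C)(C(C)C)C(C)C)c(-c2cc3c(OC)c(C)c(O[Si](C(C)C)(C(C)C)C(C)C)cc3o2)c1OCc1ccccc1)c1ccccc1 | intermediate
26 | (1R)-3-{2-(benzyloxy)-6-methoxy-3-[4-methoxy-5-methyl-6-(triisopropylsilyloxy)-1-benzofuran-2-yl]-4-(triisopropylsilyloxy)phenyl}-1-phenylpropan-1-ol | O[C@H](CCc1c(OC)cc(O[Si](C(C)C)(C(C)C)C(C)C)c(-c2cc3c(OC)c(C)c(O[Si](C(C)C)(C(C)C)C(C)C)cc3o2)c1OCc1ccccc1)c1ccccc1 | intermediate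
27 | 2-[(3R)-3-hydroxy-3-phenylpropyl]-3-methoxy-6-[4-methoxy-5-methyl-6-(triisopropylsilyloxy)-1-benzofuran-2-yl]-5-(triisopropylsilyloxy)phenol | O[C@H](CCc1c(OC)cc(O[Si](C(C)C)(C(C)C)C(C)C)c(-c2cc3c(OC)c(C)c(O[Si](C(C)C)(C(C)C)C(C)C)cc3o2)c1O)c1ccccc1 | intermediate
28 | (2S)-5-methoxy-8-[4-methoxy-5-methyl-6-(triisopropylsilyloxy)-1-benzofuran-2-yl]-2-phenyl-7-(triisopropylsilyloxy)chromane | COc1cc(O[Si](C(C)C)(C(C)C)C(C)C)c(-c2cc3c(OC)c(C)c(O[Si](C(C)C)(C(C)C)C(C)C)cc3o2)c2c1CC[C@@H](c1ccccc1)O2 | intermediate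
29 | (2S)-8-(6-hydroxy-4-methoxy-5-methyl-1-benzofuran-2-yl)-5-methoxy-2-phenyl-3,4-dihydro-2H-chromen-7-ol | COc1cc(O)c(-c2cc3c(OC)c(C)c(O)cc3o2)c2c1CC[C@@H](c1ccccc1)O2 | target

## Step count and risks

Total steps: 19. Longest linear sequence: 17 (steps 1–5, then 8–19, from 1).

**Most likely to fail, first: step 8.** Both partners are di-ortho-substituted and electron-rich, so oxidative addition into the C–I bond of 8 may be slow and 13 may homocouple. The fallback leaves palladium catalysis for stoichiometric organocopper chemistry. It sets out from 13, which is stirred with CuI in aqueous NH3–EtOH to precipitate copper(I) [4-methoxy-2,6-bis(methoxymethoxy)phenyl]acetylide F1. Heating F1 with iodophenol 8 in pyridine at 110 °C (Castro–Stephens coupling, ring closure in the same pot) gives 15, where the route is rejoined.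

**Second: step 9.** The lithiation of 15 could be diverted to the benzofuran C3–H or stall for steric reasons. The fallback formylates the A ring before the two halves are joined. It sets out from 13, which is deprotonated with n-BuLi (giving 12) and silylated with TIPSOTf to {[4-methoxy-2,6-bis(methoxymethoxy)phenyl]ethynyl}triisopropylsilane F2. F2 has a single kind of OMOM/OMe-flanked C–H; n-BuLi/TMEDA converts it into {6-methoxy-2,4-bis(methoxymethoxy)-3-[(triisopropylsilyl)ethynyl]phenyl}lithium F3. Quenching with DMF gives 6-methoxy-2,4-bis(methoxymethoxy)-3-[(triisopropylsilyl)ethynyl]benzaldehyde F4. TBAF/AcOH then gives 3-ethynyl-6-methoxy-2,4-bis(methoxymethoxy)benzaldehyde F5. Coupling F5 with 8 under the step 8 conditions passes through 3-{[2-hydroxy-6-methoxy-5-methyl-4-(triisopropylsilyloxy)phenyl]ethynyl}-6-methoxy-2,4-bis(methoxymethoxy)benzaldehyde F6 and cyclises to 17, where the route is rejoined (15 and 16 are bypassed).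

**Third: step 15.** The poisoned catalyst may be too sluggish on the hindered enone or may still cleave the benzyl ether. The fallback accepts the debenzylation instead of avoiding it. It sets out from 24, which is hydrogenated over unpoisoned Pd/C (H2, 1 atm, EtOAc–EtOH) so that C=C reduction and O-debenzylation occur together. This gives 3-{2-hydroxy-6-methoxy-3-[4-methoxy-5-methyl-6-(triisopropylsilyloxy)-1-benzofuran-2-yl]-4-(triisopropylsilyloxy)phenyl}-1-phenylpropan-1-one F7. Noyori asymmetric transfer hydrogenation of F7 with RuCl(p-cymene)[(R,R)-TsDPEN] in HCO2H–Et3N tolerates the free phenol and gives the (R)-carbinol 27, where the route is rejoined (25 and 26 are bypassed).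

## Further compounds

F1 | step 8 | copper(I) [4-methoxy-2,6-bis(methoxymethoxy)phenyl]acetylide | [Cu]C#Cc1c(OCOC)cc(OC)cc1OCOC
F2 | step 9 | {[4-methoxy-2,6-bis(methoxymethoxy)phenyl]ethynyl}triisopropylsilane | COCOc1cc(OC)cc(OCOC)c1C#C[Si](C(C)C)(C(C)C)C(C)C
F3 | step 9 | {6-methoxy-2,4-bis(methoxymethoxy)-3-[(triisopropylsilyl)ethynyl]phenyl}lithium | COCOc1c([Li])c(OC)cc(OCOC)c1C#C[Si](C(C)C)(C(C)C)C(C)C
F4 | step 9 | 6-methoxy-2,4-bis(methoxymethoxy)-3-[(triisopropylsilyl)ethynyl]benzaldehyde | COCOc1c(C=O)c(OC)cc(OCOC)c1C#C[Si](C(C)C)(C(C)C)C(C)C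
F5 | step 9 | 3-ethynyl-6-methoxy-2,4-bis(methoxymethoxy)benzaldehyde | COCOc1c(C=O)c(OC)cc(OCOC)c1C#C
F6 | step 9 | 3-{[2-hydroxy-6-methoxy-5-methyl-4-(triisopropylsilyloxy)phenyl]ethynyl}-6-methoxy-2,4-bis(methoxymethoxy)benzaldehyde | COCOc1c(C=O)c(OC)cc(OCOC)c1C#Cc1c(O)cc(O[Si](C(C)C)(C(C)C)C(C)C)c(C)c1OC
F7 | step 15 | 3-{2-hydroxy-6-methoxy-3-[4-methoxy-5-methyl-6-(triisopropylsilyloxy)-1-benzofuran-2-yl]-4-(triisopropylsilyloxy)phenyl}-1-phenylpropan-1-one | O=C(CCc1c(OC)cc(O[Si](C(C)C)(C(C)C)C(C)C)c(-c2cc3c(OC)c(C)c(O[Si](C(C)C)(C(C)C)C(C)C)cc3o2)c1O)c1ccccc1
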